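**Assumption:** ring locants are O1, C2 (aryl), C3 (CH2OH), C4 (aroyl), C5 (OCH2). The target is (2S,3R,4S), all-trans, and C4 (α to the ketone) is treated as the thermodynamic centre and set last.

## Retrosynthetic overview

1. Target 15 ⇐ its C4 epimer 14 (ring-B phenol as TIPS ether) by basic desilylation with equilibration α to the ketone.
2. The THF ring (the only ring made, O1–C2 bond) ⇐ acyclic keto-diol 13: oxidation of the 4-alkylsyringol to a p-quinone methide, then 5-exo intramolecular oxa-Michael (1,6-) addition of the primary OH; this sets C2 trans to C3.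
3. 13 ⇐ lactone 11 by LiAlH4 (lactone and acetal to 1,4-diol, pivalate off) and dithiane hydrolysis.
4. 11 ⇐ one-pot union of three fragments: lithiated aryl dithiane 6 (Michael donor), (5R)-menthyloxybutenolide 10 (acceptor, chiral auxiliary) and benzyl bromide 4 (enolate trap); this sets C3.
5. 4 and 6 come from syringaldehyde; 10 comes from furfural and (−)-menthol. The butenolide ring is sacrificial and is opened in step 9.

## Route

**Step 1**
Reactants: 1 syringaldehyde
Product: 2 4-formyl-2,6-dimethoxyphenyl pivalate
Conditions: PivCl, Et3N, DMAP (cat.), CH2Cl2, 0 °C → rt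
Reagents that add atoms: pivaloyl chloride, CC(C)(C)C(=O)Cl
Why: Phenol O-acylation; the hindered pivalate should tolerate the enolate alkylation in step 8 and is removed by LiAlH4 in step 9 without a separate step.

**Step 2**
Reactants: 2
Product: 3 4-(hydroxymethyl)-2,6-dimethoxyphenyl pivalate
Conditions: NaBH4, THF/MeOH, 0 °C
Reagents that add atoms: none
Why: Chemoselective borohydride reduction of the aldehyde; the hindered aryl ester is untouched at 0 °C.

**Step 3**
Reactants: 3
Product: 4 4-(bromomethyl)-2,6-dimethoxyphenyl pivalate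
Conditions: PBr3, CH2Cl2, 0 °C (used crude)
Reagents that add atoms: phosphorus tribromide, BrP(Br)Br
Why: Benzylic alcohol to bromide (phosphite activation, SN2); the para-acyloxy group makes the bromide less prone to ionisation than an alkoxy or silyloxy analogue.

**Step 4**
Reactants: 1 syringaldehyde
Product: 5 3,5-dimethoxy-4-(triisopropylsilyloxy)benzaldehyde
Conditions: TIPSCl, imidazole, DMF, 40 °C
Reagents that add atoms: triisopropylsilyl chloride, CC(C)[Si](Cl)(C(C)C)C(C)C
Why: Phenol silylation; the aryl TIPS ether withstands BF3, n-BuLi, LiAlH4 and DDQ.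

**Step 5**
Reactants: 5
Product: 6 2-[3,5-dimethoxy-4-(triisopropylsilyloxy)phenyl]-1,3-dithiane
Conditions: HS(CH2)3SH, BF3·OEt2 (cat.), CH2Cl2, 0 °C → rt
Reagents that add atoms: propane-1,3-dithiol, SCCCS
Why: Thioacetalisation gives the Corey–Seebach acyl-anion precursor for the aroyl group.

**Step 6**
Reactants: 7 furfural
Product: 8 5-hydroxy-2(5H)-furanone (racemic)
Conditions: O2, rose bengal (cat.), MeOH, hν (visible), rt
Reagents that add atoms: dioxygen, O=O
Why: Singlet-oxygen [4+2] photooxygenation of the furan; methanolysis of the endoperoxide expels the formyl carbon as methyl formate.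

**Step 7**
Reactants: 8; 9 (−)-menthol
Product: 10 (5R)-5-[(1R,2S,5R)-menthyloxy]-2(5H)-furanone
Conditions: CSA (cat.), toluene, reflux (Dean–Stark); crystallise from petroleum ether, re-equilibrate the mother liquor with acid and recrystallise
Reagents that add atoms: none
Why: Acid-catalysed acetalisation gives both C5 epimers; the (5R) epimer crystallises while the acetal centre equilibrates (crystallisation-induced asymmetric transformation).

**Step 8**
Reactants: 6; 10; 4
Product: 11 (3R,4R,5R)-3-[(3,5-dimethoxy-4-pivaloyloxyphenyl)methyl]-4-{2-[3,5-dimethoxy-4-(triisopropylsilyloxy)phenyl]-1,3-dithian-2-yl}-5-(menthyloxy)dihydrofuran-2(3H)-one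
Conditions: 6, n-BuLi, THF, −78 → −20 °C; 10 (1.05 equiv), −78 °C; then 4, DMPU, −78 °C → rt
Reagents that add atoms: none
Why: Tandem Michael addition–enolate alkylation. The lithiated dithiane adds 1,4 to the butenolide anti to the menthyloxy group, and the lactone enolate is benzylated anti to the bulky dithianyl group (3,4-trans, 4,5-trans); this fixes the carbon that becomes C3 of the target as R.

**Step 9**
Reactants: 11
Product: 12 (2R,3R)-2-[(4-hydroxy-3,5-dimethoxyphenyl)methyl]-3-{2-[3,5-dimethoxy-4-(triisopropylsilyloxy)phenyl]-1,3-dithian-2-yl}butane-1,4-diol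
Conditions: LiAlH4 (excess), THF, 0 °C → rt; Rochelle-salt work-up (menthol recovered)
Reagents that add atoms: none
Why: Hydride reduction of the lactone and of the aldehyde released from the acetal carbon gives the 1,4-diol; the same reagent cleaves the pivalate. Dithiane and TIPS ether are inert and no stereocentre is touched.

**Step 10**
Reactants: 12
Product: 13 (2R,3R)-1-[3,5-dimethoxy-4-(triisopropylsilyloxy)phenyl]-4-hydroxy-3-[(4-hydroxy-3,5-dimethoxyphenyl)methyl]-2-(hydroxymethyl)butan-1-one (in equilibrium with its five-membered hemiketal)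
Conditions: MeI, CaCO3, MeCN/H2O (9:1), 45 °C
Reagents that add atoms: water, O
Why: Alkylative dithiane hydrolysis (S-methylation, then hydrolysis of the aryl-stabilised thionium ion); it is non-oxidative, so the free electron-rich phenol survives, and CaCO3 buffers the HI.

**Step 11 (key ring closure)**
Reactants: 13
Product: 14 [(2S,3R,4R)-2-(4-hydroxy-3,5-dimethoxyphenyl)-3-(hydroxymethyl)tetrahydrofuran-4-yl][3,5-dimethoxy-4-(triisopropylsilyloxy)phenyl]methanone (3,4-cis; may sit partly as the bicyclic hemiketal)
Conditions: DDQ (1.05 equiv), CH2Cl2, 0 °C → rt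
Reagents that add atoms: none
Why: DDQ dehydrogenates the 4-alkyl-2,6-dimethoxyphenol to a p-quinone methide, and the CH2OH on the carbon α to the ketone closes the ring by a 5-exo-trig intramolecular oxa-Michael (1,6-) addition with rearomatisation. The aryl group ends up trans to the adjacent CH2OH (least-strained transition state, and reversible through the quinone methide under the acidic DDQH2), giving C2 = S.

**Step 12**
Reactants: 14
Product: 15 target, [(2S,3R,4S)-2-(4-hydroxy-3,5-dimethoxyphenyl)-3-(hydroxymethyl)tetrahydrofuran-4-yl](4-hydroxy-3,5-dimethoxyphenyl)methanone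
Conditions: K2CO3, MeOH, rt → 40 °C; aq. NH4Cl quench
Reagents that add atoms: none
Why: Methanolysis of the aryl silyl ether (the p-acylphenoxide is a good leaving group) and enolisation–reprotonation α to the ketone; thermodynamic epimerisation puts the aroyl group trans to the CH2OH, so C4 goes from R to S and the ring becomes all-trans.

## Compound list

1 | syringaldehyde | COc1cc(C=O)cc(OC)c1O | starting material
2 | 4-formyl-2,6-dimethoxyphenyl pivalate | COc1cc(C=O)cc(OC)c1OC(=O)C(C)(C)C | intermediate
3 | 4-(hydroxymethyl)-2,6-dimethoxyphenyl pivalate | COc1cc(CO)cc(OC)c1OC(=O)C(C)(C)C | intermediate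
4 | 4-(bromomethyl)-2,6-dimethoxyphenyl pivalate | COc1cc(CBr)cc(OC)c1OC(=O)C(C)(C)C | intermediate
5 | 3,5-dimethoxy-4-(triisopropylsilyloxy)benzaldehyde | COc1cc(C=O)cc(OC)c1O[Si](C(C)C)(C(C)C)C(C)C | intermediate
6 | 2-[3,5-dimethoxy-4-(triisopropylsilyloxy)phenyl]-1,3-dithiane | COc1cc(C2SCCCS2)cc(OC)c1O[Si](C(C)C)(C(C)C)C(C)C | intermediate
7 | furfural | O=Cc1ccco1 | starting material
8 | 5-hydroxy-2(5H)-furanone (racemic) | O=C1C=CC(O)O1 | intermediate
9 | (−)-menthol, (1R,2S,5R) | C[C@@H]1CC[C@H]([C@@H](C1)O)C(C)C | starting material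
10 | (5R)-5-[(1R,2S,5R)-menthyloxy]-2(5H)-furanone | O=C1C=C[C@H](O[C@@H]2C[C@H](C)CC[C@H]2C(C)C)O1 | intermediate
11 | (3R,4R,5R) benzyl/dithianyl/menthyloxy lactone | O=C1O[C@@H](O[C@@H]2C[C@H](C)CC[C@H]2C(C)C)[C@H](C3(c4cc(OC)c(O[Si](C(C)C)(C(C)C)C(C)C)c(OC)c4)SCCCS3)[C@H]1Cc5cc(OC)c(OC(=O)C(C)(C)C)c(OC)c5 | intermediate
12 | (2R,3R) dithianyl 1,4-diol, ring-A phenol free | OC[C@H](Cc1cc(OC)c(O)c(OC)c1)[C@H](CO)C2(c3cc(OC)c(O[Si](C(C)C)(C(C)C)C(C)C)c(OC)c3)SCCCS2 | intermediate
13 | (2R,3R) keto-diol | OC[C@H](Cc1cc(OC)c(O)c(OC)c1)[C@H](CO)C(=O)c2cc(OC)c(O[Si](C(C)C)(C(C)C)C(C)C)c(OC)c2 | intermediate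
14 | (2S,3R,4R) 3,4-cis tetrahydrofuran, TIPS ether | COc1cc(C(=O)[C@H]2CO[C@H](c3cc(OC)c(O)c(OC)c3)[C@H]2CO)cc(OC)c1O[Si](C(C)C)(C(C)C)C(C)C | intermediate
15 | (2S,3R,4S) all-trans tetrahydrofuran, CID53356211 | COc1cc(C(=O)[C@@H]2CO[C@H](c3cc(OC)c(O)c(OC)c3)[C@H]2CO)cc(OC)c1O | target

## Summary

Total steps: 12.
Longest linear sequence: 8 (steps 1, 2, 3, 8, 9, 10, 11, 12); the other two branches are steps 4–5 and 6–7.

Steps most likely to fail:

1. **Step 11 (DDQ quinone-methide generation and oxa-Michael closure).** Risks are over-oxidation of the product's benzylic C–H and side reactions of the quinone methide. Fallback: generate the same quinone methide without an oxidant. Trap the step-8 enolate with aldehyde 2 (aldol) instead of bromide 4, carry the benzylic OH through steps 9–10, and let the p-hydroxybenzyl alcohol dehydrate to the quinone methide with cat. CSA; it then cyclises in the same 5-exo oxa-Michael mode.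

2. **Step 8 (three-component Michael–alkylation).** Risks are sluggish benzylation of the hindered enolate and attack on the pivalate. Fallback: drop the one-pot union and set C3 with an Evans auxiliary. Make (R)-4-[(4-protected-oxy-3,5-dimethoxyphenyl)methyl]dihydrofuran-2(3H)-one by Evans alkylation, carry out an aldol reaction with aldehyde 5, reduce to the triol with LiAlH4, and oxidise the benzylic alcohol selectively with MnO2 to reach a 13-type keto-diol.

3. **Step 12 (desilylation and C4 equilibration).** The 3,4-cis isomer can hide as a cis-fused bicyclic hemiketal, which may leave the equilibrium incomplete. Fallback: silylate the primary OH of 14 (TBSCl) so no hemiketal can form, epimerise with DBU (the all-trans isomer is then clearly favoured), and remove both silyl groups with TBAF or HF·pyridine.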